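## The problem

Compound 24 is a bicyclo[9.3.1]pentadecane. Ring A (C11–C12–C13–C14–C1–C15) and a twelve-membered ring (C1 through C2…C10 to C11, closed by C15) share the bridgeheads C1 and C11 and the CMe2 carbon C15, and the arms C2 and C10 leave ring A from opposite faces. Seven stereocentres have to be set (1R, 3R, 4S, 7R, 8R, 10R, 11S). C1 and C10 lie too far from each other and from the oxiranes to steer one another, so both are best bought; the cis-oxirane at C3/C4 and the trans-oxirane at C7/C8 call for a Z and an E trisubstituted olefin and reagent control; only C11, 1,3 to C1 across C15, can be left to the substrate. The fragile groups are the α-methylene ketone (C18=C12–C13=O), which tolerates neither nucleophiles nor base, the two trisubstituted oxiranes, which do not tolerate acid, and the C10 acetate, so the enone has to appear last and under neutral conditions. A short route is possible because C15 joins C1 to C11 as in the verticillen-12-yl cation: breaking C11–C15 opens both rings at once to a fourteen-membered ring with an isopropenyl group on C1. If C11=C12 is then an enone with an acetoxymethyl group on C12, a nucleophilic tertiary C15 radical faces an electrophilic C11, and loss of the C18 acetate after the addition gives the exocyclic enone of 24 directly.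

## Retrosynthesis

**C11–C15 (24 ⇒ 23).** The first cut is the bond between the bridgehead C11 and the quaternary C15. Cutting C1–C15 instead would put the bought stereocentre into the bond-forming step, and a cut inside the twelve-membered ring would leave ring A, with both bridgeheads and two different arms, to a separate multi-step construction. Precursor 23 is monocyclic, has one stereocentre fewer and holds every oxygen of 24 plus one acetate that serves as leaving group. The forward reaction must make a radical at C15 from the isopropenyl group, attack C11 from the face that gives the trans bridge, and end by expelling the C18 acetate.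

**Oxiranes and ketone (23 ⇒ 22 ⇒ 21).** The C13 ketone is taken back to the alcohol 22 and the four C–O bonds of the oxiranes to the olefins of triene 21. Earlier epoxidation would expose the oxiranes to hydride and low-valent chromium; later, the acetoxymethyl enone of 23 would meet aqueous carbonate and peroxymonosulfate. In 21 the C11=C12 olefin carries three allylic oxygens and is switched off, so the forward step only has to prefer the two trisubstituted olefins over the isopropenyl group and to choose the right face of each. One enantiomer of the Shi ketone should serve both olefins, because the Z and the E olefin present their single vinylic hydrogen in the same way.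

**C12–C13 (21 ⇒ 20).** The ring is opened between the alkenyl carbon C12 and the carbinol carbon C13, giving the bromo aldehyde 20. A cut at C11=C12 (ring closure by olefination) would need a β-ketophosphonate with CH2OR on its α-carbon, which invites β-elimination and leaves the olefin geometry to the ring closure. A cut at C5–C6 (allyl sulfone alkylation) adds a reductive desulfonylation. With the chosen cut the E geometry is fixed before the ring exists, the chromium reagent tolerates acetates, and the product is one oxidation away from the enone. The forward reaction must close a fourteen-membered ring at high dilution.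

**C11=C12 and the C18 oxidation level (20 ⇒ 19 ⇒ 18 ⇒ 17).** Diacetate 20 comes from diol aldehyde 19, and 19 from bromo ester 18 by one hydride reduction that turns the Weinreb amide into the C13 aldehyde, the ester into the C18 alcohol and the C10 pivalate into the free alcohol. This triple duty is why C13 travels as a Weinreb amide and O10 as a pivalate. Ester 18 is cut at C11=C12 to aldehyde 17 and a bromophosphonoacetate; a trifluoroethyl phosphonate is required, because only the kinetic olefination places C10 cis to the ester carbon (later C18) and the bromine (later C13) trans to C10.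

**C4–C5 (17 ⇒ 16 ⇒ 15 ⇒ 7 + 13).** Aldehyde 17 is the oxidation product of alcohol 16, unmasked from PMB ether 15. Compound 15 is cut between the olefinic C4 and the saturated C5 into the Z-alkenyl iodide 7 and diene 13, to be joined by hydroboration and B-alkyl Suzuki–Miyaura coupling. A cut at C5–C6 would be an allyl–allyl union with its regiochemical ambiguity, and a cut at C6–C7 would need a Z-configured diene on the carvone side. With the chosen cut each olefin geometry is carried by one partner (Z in 7, E in 13), the coupling only has to retain them, and each fragment holds one stereocentre.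

**The C1 fragment (7 ⇒ 6 ⇒ 5 ⇒ 2 ⇒ 1).** Iodide 7 is cut at C3=C4 to aldehyde 6 (iodo-ylide olefination), 6 is the Weinreb amide of aldehyde acid 5, and 5 results from (R)-carvone 1 by excision of its methyl-bearing ring carbon through epoxide 2. Cleaving carvone on the other side of the carbonyl would keep its Z olefin, but it would leave an aldehyde directly on the stereocentre, β,γ-unsaturated, epimerisable and one carbon short of C13. Excision leaves C1 β to both carbonyl groups and delivers C13 and C3 at the right oxidation levels; the price is that the Z olefin is remade in step 4.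

**The C10 fragment (13 ⇒ 12 ⇒ 10 ⇒ 9 ⇒ 8).** Pivalate 13 is the ester of dienol 12. Dienol 12 is cut at C6–C7 and at C8–CH3 (carboalumination of alkynol 10, then coupling with vinyl bromide), and 10 at C8–C9 (acetylide opening of PMB glycidyl ether 9, made from (S)-glycidol 8). Glycidol supplies C9–C11 with the C10 oxygen in place, so no carbonyl is ever generated at C10, where the β,γ-olefin would make it prone to isomerisation.

## Roads not taken

**Alternative 1:** The cut falls on both sides of a propyne unit (A4): a ring-A iodide A2, in which the C11–C15 bond exists from the start, and a Grignard reagent A3 carrying C5–C10 are stitched together. In the forward step the alkylcopper from A3 and CuBr·SMe2 adds syn across A4 (C4–C5), and the Z-alkenylcopper is alkylated by A2 (C2–C3) to give A1.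
- Merits: the Z geometry follows from the syn addition and should be cleaner than that of an iodo-ylide olefination, so in this respect the road is better than step 4 of the chosen plan. It is a three-component union, and it needs no macrocyclic radical step.
- Weak points: A2 is a β-branched primary iodide next to the quaternary C15, a poor electrophile for an alkenylcopper. A1 still lacks the C10–C11 bond, so the twelve-membered ring would have to be closed at its most hindered position, with C10 and C11 created there and the exocyclic methylene, both oxiranes and the acetate still to come.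
- Comparison: the chosen plan buys C10, settles both rings and C11 in one step from a monocyclic precursor, and reaches that precursor by standard couplings. Against this, its key step is without direct precedent, whereas every step of Alternative 1 is of a known type.

**Alternative 2:** The cut is C8–C9. A seco compound A6, with ring A complete, a methyl alkyne at C7≡C8 and a terminal oxirane at C9–C10, would be closed with Ni(cod)2, PBu3 and Et3B to the dienol A5, forming the bond, the E olefin and the C10 alcohol in one operation.
- Merits: the ring closure is atom-economical, the C10 configuration comes from an oxirane, and C1 and C11 are set beforehand in a six-membered ring by ordinary means. That removes the face-selection risk of the chosen plan, which is a real advantage.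
- Weak points: insertion into a dialkyl alkyne (methyl against chain) has little regiochemical bias. Reductive alkyne–oxirane coupling is established for small rings and for biased alkynes, not for a twelve-membered carbocycle. After closure, A5 still needs acetylation, ketal removal and two epoxidations, and A6 itself requires a long ring-A synthesis with the trans relation of C1 and C11 already built.
- Comparison: the chosen plan sets a precedented ring closure (step 15) and a far shorter access to its cyclisation substrate against the better stereochemical security of Alternative 2.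

**Alternative 3:** The cut is C6–C7. A seco diiodide A8 would undergo zinc insertion at the primary C6 iodide and coupling with the E-alkenyl iodide at C7 (Pd2(dba)3, tri-2-furylphosphine) to give A7, which lacks only the 7,8-oxirane.
- Merits: this is the latest possible ring closure, one epoxidation of the only electron-rich olefin away from the target. Alkylzinc reagents tolerate ketone, ester and oxirane, and C11 is again set conventionally. In end-game brevity and stereochemical security it is better than the chosen plan.
- Weak points: zinc must choose the alkyl iodide over the alkenyl iodide in the presence of an α-methylene ketone that is itself reducible and a Michael acceptor. A twelve-membered ring closure through an unstabilised alkylzinc at high dilution competes with protodemetalation and β-hydride loss. A8 demands ring A with enone, oxirane, acetate and two different iodides in place.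
- Comparison: the chosen plan offers a cyclisation substrate assembled from carvone and glycidol in which no ring has to be built before the key step.

Key step: step 18

Assumption: 21 and 22 are carried as mixtures of the two C13 epimers, since this centre becomes the ketone in step 17; locants are those of the verticillane skeleton throughout.

## Route

Step 1
Reactants: 1 (R)-carvone
Product: 2 (1R,4R,6R)-1-methyl-4-(prop-1-en-2-yl)-7-oxabicyclo[4.1.0]heptan-2-one
Conditions: H2O2 (30% aq.), NaOH (cat.), MeOH, 0 °C
Reagents that add atoms: hydrogen peroxide, OO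
Why: Weitz–Scheffer nucleophilic epoxidation touches only the enone and leaves the isopropenyl group alone; hydroperoxide adds anti to the isopropenyl group, and both new centres are excised in step 2.

Step 2
Reactants: 2 (1R,4R,6R)-1-methyl-4-(prop-1-en-2-yl)-7-oxabicyclo[4.1.0]heptan-2-one
Product: 5 (3R)-5-oxo-3-(prop-1-en-2-yl)pentanoic acid, via ketodiol 3 (not isolated), via diketo aldehyde 4 (not isolated)
Conditions: H5IO6 (3 equiv), THF/H2O, 0 °C to rt
Reagents that add atoms: water, O
Why: Periodic acid opens the epoxy ketone to ketodiol 3, then glycol cleavage and α-diketone cleavage excise the methyl-bearing carbon as acetic acid. The former C5 of carvone becomes C1, β to both new carbonyl groups and therefore not epimerisable; periodate does not attack the isopropenyl group.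

Step 3
Reactants: 5 (3R)-5-oxo-3-(prop-1-en-2-yl)pentanoic acid
Product: 6 (3R)-N-methoxy-N-methyl-5-oxo-3-(prop-1-en-2-yl)pentanamide
Conditions: MeNHOMe·HCl, EDC·HCl, N-methylmorpholine, CH2Cl2, 0 °C to rt
Reagents that add atoms: N,O-dimethylhydroxylamine hydrochloride, CNOC.Cl
Why: Carbodiimide amidation gives the Weinreb amide; the secondary hydroxylamine cannot condense irreversibly with the aldehyde, which is carried through unchanged.

Step 4
Reactants: 6 (3R)-N-methoxy-N-methyl-5-oxo-3-(prop-1-en-2-yl)pentanamide
Product: 7 (3R,5Z)-6-iodo-N-methoxy-N-methyl-3-(prop-1-en-2-yl)hept-5-enamide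
Conditions: [Ph3PCH2CH3]I, n-BuLi, THF; I2, −78 °C; NaN(SiMe3)2, −20 °C; then 6, −78 °C
Reagents that add atoms: ethyltriphenylphosphonium iodide, CC[P+](c1ccccc1)(c1ccccc1)c1ccccc1.[I-]; iodine, II
Why: Stork–Zhao olefination: the α-iodo ylide adds to the aldehyde under kinetic control and gives the (Z)-2-iodoalk-2-ene, which fixes the later C3=C4 geometry. The Weinreb amide does not react with the ylide at this temperature.

Step 5
Reactants: 8 (S)-glycidol
Product: 9 (R)-2-{[(4-methoxybenzyl)oxy]methyl}oxirane
Conditions: NaH, 4-methoxybenzyl chloride, Bu4NI (cat.), THF/DMF, 0 °C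
Reagents that add atoms: 4-methoxybenzyl chloride, COc1ccc(CCl)cc1
Why: Williamson etherification of the primary alkoxide; the stereocentre is not touched (the descriptor changes only because the priorities change).

Step 6
Reactants: 9 (R)-2-{[(4-methoxybenzyl)oxy]methyl}oxirane
Product: 10 (2R)-1-[(4-methoxybenzyl)oxy]pent-4-yn-2-ol
Conditions: LiC≡CH·H2NCH2CH2NH2, DMSO, rt
Reagents that add atoms: lithium acetylide ethylenediamine complex, [Li+].[C-]#C.NCCN
Why: SN2 opening of the terminal oxirane by acetylide at the unsubstituted carbon (later C9) leaves the C10–O bond and its configuration intact.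

Step 7
Reactants: 10 (2R)-1-[(4-methoxybenzyl)oxy]pent-4-yn-2-ol
Product: 12 (2R,4E)-1-[(4-methoxybenzyl)oxy]-4-methylhepta-4,6-dien-2-ol, via alkenylalane 11 (not isolated)
Conditions: Me3Al (3 equiv), Cp2ZrCl2 (cat.), CH2Cl2, 0 °C to rt; then vinyl bromide, ZnCl2, Pd(PPh3)4 (cat.), THF, rt
Reagents that add atoms: trimethylaluminium, C[Al](C)C; vinyl bromide, C=CBr
Why: Negishi zirconium-catalysed carboalumination adds methyl (to C8) and aluminium syn across the terminal alkyne and so fixes the E geometry of C7=C8. The alkenylalane 11 is then coupled with vinyl bromide with retention (alkenyl–alkenyl Negishi coupling); the free hydroxyl is carried as its aluminium alkoxide.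

Step 8
Reactants: 12 (2R,4E)-1-[(4-methoxybenzyl)oxy]-4-methylhepta-4,6-dien-2-ol
Product: 13 (2R,4E)-1-[(4-methoxybenzyl)oxy]-4-methylhepta-4,6-dien-2-yl pivalate
Conditions: PivCl, pyridine, DMAP (cat.), CH2Cl2, 0 °C to rt
Reagents that add atoms: pivaloyl chloride, CC(C)(C)C(=O)Cl
Why: Acylation of the secondary alcohol; the pivalate resists aqueous base and acyl migration in steps 9–12 and is removed by hydride in step 13.

Step 9
Reactants: 13 (2R,4E)-1-[(4-methoxybenzyl)oxy]-4-methylhepta-4,6-dien-2-yl pivalate; 7 (3R,5Z)-6-iodo-N-methoxy-N-methyl-3-(prop-1-en-2-yl)hept-5-enamide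
Product: 15 (3R,5Z,9E,12R)-N-methoxy-13-[(4-methoxybenzyl)oxy]-N,6,10-trimethyl-12-(pivaloyloxy)-3-(prop-1-en-2-yl)trideca-5,9-dienamide, via alkylborane 14 (not isolated)
Conditions: 9-BBN, THF, 0 °C to rt; then 7, Pd(dppf)Cl2 (cat.), AsPh3, Cs2CO3, DMF/H2O, rt
Reagents that add atoms: none
Why: 9-BBN hydroborates only the monosubstituted terminus of the diene, placing boron on C5. B-alkyl Suzuki–Miyaura coupling of 14 with the Z-alkenyl iodide forms C4–C5 with retention of both olefin geometries; ester, Weinreb amide and PMB ether are inert.

Step 10
Reactants: 15 (3R,5Z,9E,12R)-N-methoxy-13-[(4-methoxybenzyl)oxy]-N,6,10-trimethyl-12-(pivaloyloxy)-3-(prop-1-en-2-yl)trideca-5,9-dienamide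
Product: 16 (3R,5Z,9E,12R)-13-hydroxy-N-methoxy-N,6,10-trimethyl-12-(pivaloyloxy)-3-(prop-1-en-2-yl)trideca-5,9-dienamide
Conditions: DDQ, CH2Cl2/pH 7 buffer, 0 °C
Reagents that add atoms: none
Why: Oxidative cleavage of the PMB ether under buffered, near-neutral conditions, where the adjacent pivalate should not migrate.

Step 11
Reactants: 16 (3R,5Z,9E,12R)-13-hydroxy-N-methoxy-N,6,10-trimethyl-12-(pivaloyloxy)-3-(prop-1-en-2-yl)trideca-5,9-dienamide
Product: 17 (3R,5Z,9E,12R)-N-methoxy-N,6,10-trimethyl-13-oxo-12-(pivaloyloxy)-3-(prop-1-en-2-yl)trideca-5,9-dienamide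
Conditions: Dess–Martin periodinane, NaHCO3, CH2Cl2, 0 °C to rt
Reagents that add atoms: none
Why: Dess–Martin oxidation of the primary alcohol under buffered conditions; the α-acyloxy aldehyde is used at once so that C10 is not epimerised.

Step 12
Reactants: 17 (3R,5Z,9E,12R)-N-methoxy-N,6,10-trimethyl-13-oxo-12-(pivaloyloxy)-3-(prop-1-en-2-yl)trideca-5,9-dienamide
Product: 18 methyl (2E,4R,6E,10Z,13R)-2-bromo-15-[methoxy(methyl)amino]-6,10-dimethyl-15-oxo-4-(pivaloyloxy)-13-(prop-1-en-2-yl)pentadeca-2,6,10-trienoate
Conditions: (CF3CH2O)2P(O)CHBrCO2Me, KN(SiMe3)2, 18-crown-6, THF, −78 °C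
Reagents that add atoms: methyl bromo[bis(2,2,2-trifluoroethoxy)phosphoryl]acetate, COC(=O)C(Br)P(=O)(OCC(F)(F)F)OCC(F)(F)F
Why: Horner–Wadsworth–Emmons olefination with a Still–Gennari-type trifluoroethyl phosphonate; fast, irreversible elimination gives the isomer with the aldehyde residue cis to the ester, the (E)-α-bromoacrylate. This places C10 cis to the future C18 and the bromine (the future C13) trans to C10.

Step 13
Reactants: 18 methyl (2E,4R,6E,10Z,13R)-2-bromo-15-[methoxy(methyl)amino]-6,10-dimethyl-15-oxo-4-(pivaloyloxy)-13-(prop-1-en-2-yl)pentadeca-2,6,10-trienoate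
Product: 19 (3R,5Z,9E,12R,13E)-14-bromo-12,15-dihydroxy-6,10-dimethyl-3-(prop-1-en-2-yl)pentadeca-5,9,13-trienal
Conditions: i-Bu2AlH (excess), CH2Cl2, −78 °C
Reagents that add atoms: none
Why: One hydride reagent does three known jobs: Weinreb amide to aldehyde (the chelated tetrahedral intermediate survives until work-up), enoate to allylic alcohol by 1,2-reduction, and pivalate to alcohol. The alkenyl bromide and the olefins are inert.

Step 14
Reactants: 19 (3R,5Z,9E,12R,13E)-14-bromo-12,15-dihydroxy-6,10-dimethyl-3-(prop-1-en-2-yl)pentadeca-5,9,13-trienal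
Product: 20 (2E,4R,6E,10Z,13R)-2-bromo-6,10-dimethyl-15-oxo-13-(prop-1-en-2-yl)pentadeca-2,6,10-triene-1,4-diyl diacetate
Conditions: Ac2O, pyridine, DMAP (cat.), CH2Cl2, 0 °C
Reagents that add atoms: acetic anhydride, CC(=O)OC(C)=O
Why: Acetylation of both hydroxyls installs the C10 acetate of the target and the C18 leaving group in one operation; the aldehyde is unaffected.

Step 15
Reactants: 20 (2E,4R,6E,10Z,13R)-2-bromo-6,10-dimethyl-15-oxo-13-(prop-1-en-2-yl)pentadeca-2,6,10-triene-1,4-diyl diacetate
Product: 21 (1R,3Z,7E,10R,11E)-10-acetoxy-12-(acetoxymethyl)-4,8-dimethyl-1-(prop-1-en-2-yl)cyclotetradeca-3,7,11-trien-13-ol (locants as in 24; both C13 epimers)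
Conditions: CrCl2 (excess), NiCl2 (cat.), DMSO/THF, rt, slow addition at high dilution
Reagents that add atoms: none
Why: Nozaki–Hiyama–Kishi ring closure: zerovalent nickel inserts into the C–Br bond, the alkenyl group passes to chromium and adds to the aldehyde, forming C12–C13 with retention of the olefin geometry. Acetates are tolerated, and the new carbinol centre is removed in step 17.

Step 16
Reactants: 21 (1R,3Z,7E,10R,11E)-10-acetoxy-12-(acetoxymethyl)-4,8-dimethyl-1-(prop-1-en-2-yl)cyclotetradeca-3,7,11-trien-13-ol
Product: 22 (1S,3R,4S,7R,8R,10R,11E)-10-acetoxy-12-(acetoxymethyl)-3,4:7,8-diepoxy-4,8-dimethyl-1-(prop-1-en-2-yl)cyclotetradec-11-en-13-ol (both C13 epimers; C1 unchanged in space)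
Conditions: D-fructose-derived Shi ketone (1,2:4,5-di-O-isopropylidene-β-D-erythro-2,3-hexodiulo-2,6-pyranose, 0.6 equiv), KHSO5 (2.4 equiv), K2CO3, Bu4NHSO4 (cat.), MeCN/CH2(OMe)2/aq. Na2B4O7–Na2EDTA, 0 °C
Reagents that add atoms: potassium peroxymonosulfate, [K+].[O-]S(=O)(=O)OO
Why: Shi epoxidation through the spiro transition state of the chiral dioxirane: the catalyst reads the position of the single vinylic hydrogen, so the D-fructose ketone should give 7R,8R from the E olefin and 3R,4S from the Z olefin. The electrophilic dioxirane should prefer the two trisubstituted olefins over the 1,1-disubstituted isopropenyl group and ignore C11=C12, which carries three allylic oxygens.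

Step 17
Reactants: 22 (1S,3R,4S,7R,8R,10R,11E)-10-acetoxy-12-(acetoxymethyl)-3,4:7,8-diepoxy-4,8-dimethyl-1-(prop-1-en-2-yl)cyclotetradec-11-en-13-ol
Product: 23 (1R,3R,4S,7R,8R,10R,11E)-10-acetoxy-12-(acetoxymethyl)-3,4:7,8-diepoxy-4,8-dimethyl-1-(prop-1-en-2-yl)cyclotetradec-11-en-13-one
Conditions: Dess–Martin periodinane, NaHCO3, CH2Cl2, 0 °C to rt
Reagents that add atoms: none
Why: Buffered Dess–Martin oxidation of the allylic alcohol converges both C13 epimers on the E-enone; oxiranes and acetates are inert.

Step 18
Reactants: 23 (1R,3R,4S,7R,8R,10R,11E)-10-acetoxy-12-(acetoxymethyl)-3,4:7,8-diepoxy-4,8-dimethyl-1-(prop-1-en-2-yl)cyclotetradec-11-en-13-one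
Product: 24 (1R,3R,4S,7R,8R,10R,11S)-10-acetoxy-3,4:7,8-diepoxyverticill-12(18)-en-13-one (target)
Conditions: Fe(acac)3, PhSiH3, EtOH/HOCH2CH2OH, 60 °C, high dilution
Reagents that add atoms: none
Why: Proposed new method: Fe(acac)3 and PhSiH3 should form an iron hydride that transfers a hydrogen atom to the CH2 terminus of the isopropenyl group, giving the tertiary C15 radical; this adds to C11, the β-carbon of the enone, the C12 α-keto radical is reduced by divalent iron to the enolate, and the enolate expels the C18 acetate (E1cB) to give the exocyclic enone. The closest known reaction type is the Fe(acac)3/PhSiH3 hydrogen-atom-transfer radical conjugate addition that builds quaternary carbons and six-membered rings, together with radical additions to 2-(acetoxymethyl) acceptors that end in loss of acetate; running it across a fourteen-membered ring is new. Ring A closes 6-endo-trig (C15 onto C11, with C12 and C13 inside the new ring), favoured over 5-exo attack at C12 by the polarity match and by the full substitution of C12; the twelve-membered ring is what remains of the macrocycle on the other side of the new bond (formally 12-exo). The one new stereocentre, C11, is controlled by C1 through the ring: in a chair-like array the E geometry of C11=C12 holds C10 equatorial and anti to C13, so the trans bridge requires the C2 arm axial on C1, a position that costs little because C13 is trigonal and C15 fully substituted. The step needs this face selectivity and chemoselectivity for the isopropenyl group; the first rests on the expectation that the C2–C10 strap spans an axial and an equatorial position more readily than two equatorial ones, the second on the absence of any other unactivated alkene once both trisubstituted olefins are oxiranes. Oxiranes and acetates should be inert under these neutral conditions. If the C12 radical is quenched by hydrogen instead, the resulting β-acetoxy ketone should give 24 on brief exposure to a mild base.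

## Compound list

1 | (R)-carvone | CC1=CC[C@H](CC1=O)C(C)=C | starting material
2 | (1R,4R,6R)-1-methyl-4-(prop-1-en-2-yl)-7-oxabicyclo[4.1.0]heptan-2-one (oxirane trans to isopropenyl) | C[C@@]12O[C@@H]1C[C@@H](C(C)=C)CC2=O | intermediate
3 | (2R,3S,5R)-2,3-dihydroxy-2-methyl-5-(prop-1-en-2-yl)cyclohexan-1-one (ketodiol, not isolated) | C[C@@]1(O)[C@@H](O)C[C@@H](C(C)=C)CC1=O | intermediate
4 | (3R)-5,6-dioxo-3-(prop-1-en-2-yl)heptanal (diketo aldehyde, not isolated) | CC(=O)C(=O)C[C@H](C(C)=C)CC=O | intermediate
5 | (3R)-5-oxo-3-(prop-1-en-2-yl)pentanoic acid | OC(=O)C[C@H](C(C)=C)CC=O | intermediate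
6 | (3R)-N-methoxy-N-methyl-5-oxo-3-(prop-1-en-2-yl)pentanamide | CON(C)C(=O)C[C@H](C(C)=C)CC=O | intermediate
7 | (3R,5Z)-6-iodo-N-methoxy-N-methyl-3-(prop-1-en-2-yl)hept-5-enamide | CON(C)C(=O)C[C@H](C(C)=C)C/C=C(/C)I | intermediate
8 | (S)-glycidol | C1[C@@H](O1)CO | starting material
9 | (R)-2-{[(4-methoxybenzyl)oxy]methyl}oxirane | C1[C@@H](O1)COCc1ccc(OC)cc1 | intermediate
10 | (2R)-1-[(4-methoxybenzyl)oxy]pent-4-yn-2-ol | C#CC[C@@H](O)COCc1ccc(OC)cc1 | intermediate
11 | (E)-alkenyl(dimethyl)alane from 10, with O10 as its dimethylaluminium alkoxide (not isolated) | C[Al](C)/C=C(\C)C[C@@H](O[Al](C)C)COCc1ccc(OC)cc1 | intermediate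
12 | (2R,4E)-1-[(4-methoxybenzyl)oxy]-4-methylhepta-4,6-dien-2-ol | C=C/C=C(\C)C[C@@H](O)COCc1ccc(OC)cc1 | intermediate
13 | (2R,4E)-1-[(4-methoxybenzyl)oxy]-4-methylhepta-4,6-dien-2-yl pivalate | C=C/C=C(\C)C[C@@H](OC(=O)C(C)(C)C)COCc1ccc(OC)cc1 | intermediate
14 | B-alkyl-9-borabicyclo[3.3.1]nonane from 13, boron on C5 (not isolated) | C(C/C=C(\C)C[C@@H](OC(=O)C(C)(C)C)COCc1ccc(OC)cc1)B1C2CCCC1CCC2 | intermediate
15 | (3R,5Z,9E,12R)-N-methoxy-13-[(4-methoxybenzyl)oxy]-N,6,10-trimethyl-12-(pivaloyloxy)-3-(prop-1-en-2-yl)trideca-5,9-dienamide | CON(C)C(=O)C[C@H](C(C)=C)C/C=C(/C)CC/C=C(\C)C[C@@H](OC(=O)C(C)(C)C)COCc1ccc(OC)cc1 | intermediate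
16 | (3R,5Z,9E,12R)-13-hydroxy-N-methoxy-N,6,10-trimethyl-12-(pivaloyloxy)-3-(prop-1-en-2-yl)trideca-5,9-dienamide | CON(C)C(=O)C[C@H](C(C)=C)C/C=C(/C)CC/C=C(\C)C[C@@H](OC(=O)C(C)(C)C)CO | intermediate
17 | (3R,5Z,9E,12R)-N-methoxy-N,6,10-trimethyl-13-oxo-12-(pivaloyloxy)-3-(prop-1-en-2-yl)trideca-5,9-dienamide | CON(C)C(=O)C[C@H](C(C)=C)C/C=C(/C)CC/C=C(\C)C[C@@H](OC(=O)C(C)(C)C)C=O | intermediate
18 | methyl (2E,4R,6E,10Z,13R)-2-bromo-15-[methoxy(methyl)amino]-6,10-dimethyl-15-oxo-4-(pivaloyloxy)-13-(prop-1-en-2-yl)pentadeca-2,6,10-trienoate | CON(C)C(=O)C[C@H](C(C)=C)C/C=C(/C)CC/C=C(\C)C[C@@H](OC(=O)C(C)(C)C)/C=C(/Br)C(=O)OC | intermediate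
19 | (3R,5Z,9E,12R,13E)-14-bromo-12,15-dihydroxy-6,10-dimethyl-3-(prop-1-en-2-yl)pentadeca-5,9,13-trienal | O=CC[C@H](C(C)=C)C/C=C(/C)CC/C=C(\C)C[C@@H](O)/C=C(/Br)CO | intermediate
20 | (2E,4R,6E,10Z,13R)-2-bromo-6,10-dimethyl-15-oxo-13-(prop-1-en-2-yl)pentadeca-2,6,10-triene-1,4-diyl diacetate | O=CC[C@H](C(C)=C)C/C=C(/C)CC/C=C(\C)C[C@@H](OC(C)=O)/C=C(/Br)COC(C)=O | intermediate
21 | (1R,3Z,7E,10R,11E)-10-acetoxy-12-(acetoxymethyl)-4,8-dimethyl-1-(prop-1-en-2-yl)cyclotetradeca-3,7,11-trien-13-ol, both C13 epimers | OC1C[C@H](C(C)=C)C/C=C(/C)CC/C=C(\C)C[C@@H](OC(C)=O)/C=C1\COC(C)=O | intermediate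
22 | (1S,3R,4S,7R,8R,10R,11E)-10-acetoxy-12-(acetoxymethyl)-3,4:7,8-diepoxy-4,8-dimethyl-1-(prop-1-en-2-yl)cyclotetradec-11-en-13-ol, both C13 epimers | OC1C[C@H](C(C)=C)C[C@H]2O[C@@]2(C)CC[C@H]2O[C@]2(C)C[C@@H](OC(C)=O)/C=C1\COC(C)=O | intermediate
23 | (1R,3R,4S,7R,8R,10R,11E)-10-acetoxy-12-(acetoxymethyl)-3,4:7,8-diepoxy-4,8-dimethyl-1-(prop-1-en-2-yl)cyclotetradec-11-en-13-one | O=C1C[C@H](C(C)=C)C[C@H]2O[C@@]2(C)CC[C@H]2O[C@]2(C)C[C@@H](OC(C)=O)/C=C1\COC(C)=O | intermediate
24 | (1R,3R,4S,7R,8R,10R,11S)-10-acetoxy-3,4:7,8-diepoxyverticill-12(18)-en-13-one | C=C1C(=O)C[C@H]2C[C@H]3O[C@@]3(C)CC[C@H]3O[C@]3(C)C[C@@H](OC(C)=O)[C@H]1C2(C)C | target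

## Step count and least certain steps

Total: 18 steps. Longest linear sequence: 14 steps (steps 1–4 and 9–18, or steps 5–8 and 9–18).

**Step 18 (key step).** The most likely failure is capture of a second hydrogen atom by the C15 radical (net hydrogenation of the isopropenyl group) before it reaches C11, because the fourteen-membered ring may spend little time in the folded conformer. Addition to the wrong face of C11 is the second concern, and a change of radical source would not correct it. The fallback uses known reaction types; it sets out from 22 and returns at 24. Markovnikov hydrobromination by hydrogen-atom transfer (Co(acac)2, t-BuOOH, Et3SiH, TsBr) should convert the isopropenyl group of 22 into the tertiary bromide F1, since the oxygen-flanked C11=C12 olefin is a poor hydrogen-atom acceptor. Dess–Martin oxidation then gives the bromo enone F2. Bu3SnH added slowly with AIBN in benzene at 80 °C generates the C15 radical in a chain in which the hydrogen donor is kept scarce; tin hydride radical conjugate cyclisation, a known reaction class that includes transannular cases in macrocyclic enones, should give the β-acetoxy ketone F3 as a mixture at C12. DBU in CH2Cl2 then eliminates acetic acid to give 24.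

**Step 16.** Over-oxidation at the isopropenyl group while the slower of the two trisubstituted olefins is still being consumed is one risk. The other is erosion of reagent control at the Z olefin by the conformational bias of the macrocycle, which exposes only one face to an external oxidant. The fallback moves the epoxidation to the open chain, where both olefins are unhindered; it sets out from 18 and returns at 22. The same Shi conditions applied to 18 (the α-bromo enoate is electron-poor and inert) should give the bis-epoxide F4. i-Bu2AlH at −78 °C, where trisubstituted oxiranes should survive, gives the diol aldehyde F5, acetylation gives the diacetate F6, and the CrCl2/NiCl2 ring closure of F6 gives 22 directly.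

**Step 15.** Slow insertion of zerovalent nickel into the hindered trisubstituted alkenyl bromide would leave the aldehyde exposed to reduction and pinacol coupling by divalent chromium and favour oligomerisation over ring closure. The fallback changes the electrophile for the whole end-game; it sets out from 18 and returns at 21. Copper-mediated halogen exchange (CuI, NaI, trans-N,N′-dimethylcyclohexane-1,2-diamine, dioxane, 110 °C) on ester 18, which carries neither aldehyde nor allylic acetate, should give the iodo ester F7. Reduction as in step 13 gives the iodo diol aldehyde F8, acetylation gives the iodo diacetate F9, and the faster-inserting iodide is closed with CrCl2/NiCl2 to 21.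

**Step 9.** Loss of regiocontrol in the hydroboration of the conjugated diene (boron at C6, or 1,4-addition giving allylic boranes) would lead to branched or transposed coupling products. The fallback replaces the borane by an alkylzinc made from a defined primary iodide; it sets out from 10 and returns at 15. Carboalumination of 10 as in step 7, conversion of alane 11 into its ate complex with n-BuLi and opening of oxirane should give the diol F10. Iodination of the primary hydroxyl (I2, PPh3, imidazole) gives the iodo alcohol F11, and pivaloylation gives the iodo pivalate F12. Zinc insertion (Zn, LiCl, THF) and coupling with 7 under Pd(PPh3)4 give 15.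

**Step 2.** The one-flask sequence may stall at the hydrolysis of the deactivated epoxy ketone, and the water-soluble aldehyde acid may be lost on isolation or close to a hydroxy lactone that couples poorly in step 3. The fallback separates the events and carries a neutral ester; it sets out from 2 and returns at 7. Dilute H2SO4 in THF/H2O gives ketodiol 3, now isolated. Pb(OAc)4 in MeOH/benzene cleaves it to the methyl ester aldehyde F13. The olefination of step 4 applied to F13 gives the iodo ester F14, and MeNHOMe·HCl with i-PrMgCl in THF at −20 °C converts F14 into 7.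

## Further compounds

F1 | step 18 | tertiary bromide of 22: 1-(2-bromopropan-2-yl) in place of isopropenyl, both C13 epimers | OC1C[C@H](C(C)(C)Br)C[C@H]2O[C@@]2(C)CC[C@H]2O[C@]2(C)C[C@@H](OC(C)=O)/C=C1\COC(C)=O
F2 | step 18 | tertiary bromide of 23: 1-(2-bromopropan-2-yl) in place of isopropenyl | O=C1C[C@H](C(C)(C)Br)C[C@H]2O[C@@]2(C)CC[C@H]2O[C@]2(C)C[C@@H](OC(C)=O)/C=C1\COC(C)=O
F3 | step 18 | 10-acetoxy-12-(acetoxymethyl)-3,4:7,8-diepoxyverticillan-13-one, configured as 24, both C12 epimers | CC(=O)OCC1C(=O)C[C@H]2C[C@H]3O[C@@]3(C)CC[C@H]3O[C@]3(C)C[C@@H](OC(C)=O)[C@H]1C2(C)C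
F4 | step 16 | bis-epoxide of 18 (oxiranes as in 22) | CON(C)C(=O)C[C@H](C(C)=C)C[C@H]1O[C@@]1(C)CC[C@H]1O[C@]1(C)C[C@@H](OC(=O)C(C)(C)C)/C=C(/Br)C(=O)OC
F5 | step 16 | bis-epoxide of 19 | O=CC[C@H](C(C)=C)C[C@H]1O[C@@]1(C)CC[C@H]1O[C@]1(C)C[C@@H](O)/C=C(/Br)CO
F6 | step 16 | bis-epoxide of 20 | O=CC[C@H](C(C)=C)C[C@H]1O[C@@]1(C)CC[C@H]1O[C@]1(C)C[C@@H](OC(C)=O)/C=C(/Br)COC(C)=O
F7 | step 15 | iodo analogue of 18 (2-iodo, 2E) | CON(C)C(=O)C[C@H](C(C)=C)C/C=C(/C)CC/C=C(\C)C[C@@H](OC(=O)C(C)(C)C)/C=C(/I)C(=O)OC
F8 | step 15 | iodo analogue of 19 | O=CC[C@H](C(C)=C)C/C=C(/C)CC/C=C(\C)C[C@@H](O)/C=C(/I)CO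
F9 | step 15 | iodo analogue of 20 | O=CC[C@H](C(C)=C)C/C=C(/C)CC/C=C(\C)C[C@@H](OC(C)=O)/C=C(/I)COC(C)=O
F10 | step 9 | (2R,4E)-1-[(4-methoxybenzyl)oxy]-4-methylhept-4-ene-2,7-diol | OCC/C=C(\C)C[C@@H](O)COCc1ccc(OC)cc1
F11 | step 9 | (2R,4E)-7-iodo-1-[(4-methoxybenzyl)oxy]-4-methylhept-4-en-2-ol | ICC/C=C(\C)C[C@@H](O)COCc1ccc(OC)cc1
F12 | step 9 | (2R,4E)-7-iodo-1-[(4-methoxybenzyl)oxy]-4-methylhept-4-en-2-yl pivalate | ICC/C=C(\C)C[C@@H](OC(=O)C(C)(C)C)COCc1ccc(OC)cc1
F13 | step 2 | methyl (3R)-5-oxo-3-(prop-1-en-2-yl)pentanoate | COC(=O)C[C@H](C(C)=C)CC=O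
F14 | step 2 | methyl (3R,5Z)-6-iodo-3-(prop-1-en-2-yl)hept-5-enoate | COC(=O)C[C@H](C(C)=C)C/C=C(/C)I
A1 | alternative 1 | ring A carrying the complete Z,E-diene chain (product of the carbocupration–alkylation) | CC(C)(C)[Si](C)(C)OCC/C(C)=C/CC/C(C)=C\C[C@@H]1CC2(OCCO2)C=CC1(C)C
A2 | alternative 1 | ring-A iodide: 9-(iodomethyl)-8,8-dimethyl-1,4-dioxaspiro[4.5]dec-6-ene, configured at the CH as C1 of 24 | IC[C@@H]1CC2(OCCO2)C=CC1(C)C
A3 | alternative 1 | Grignard reagent carrying C5–C10: (E)-6-(tert-butyldimethylsilyloxy)-4-methylhex-3-enylmagnesium bromide | CC(C)(C)[Si](C)(C)OCC/C(C)=C/CC[Mg]Br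
A4 | alternative 1 | propyne | CC#C
A5 | alternative 2 | macrocyclic dienol with C13 as ethylene ketal (product of the reductive coupling) | C=C1C2(OCCO2)C[C@H]3C/C=C(C)\CC/C=C(\C)C[C@@H](O)[C@H]1C3(C)C
A6 | alternative 2 | seco compound: ring A with the Z chain ending in a methyl alkyne on C1 and a terminal oxirane on C11 | C=C1C2(OCCO2)C[C@@H](C/C=C(C)\CCC#CC)C(C)(C)[C@@H]1[C@H]1CO1
A7 | alternative 3 | 24 lacking the 7,8-oxirane oxygen (E olefin at C7=C8) | C=C1C(=O)C[C@H]2C[C@H]3O[C@@]3(C)CC/C=C(\C)C[C@@H](OC(C)=O)[C@H]1C2(C)C
A8 | alternative 3 | seco diiodide: ring A enone with the primary C6 iodide on the C1 arm and the E-alkenyl iodide on the C11 arm | C=C1C(=O)C[C@@H](C[C@H]2O[C@@]2(C)CCI)C(C)(C)[C@@H]1[C@H](OC(C)=O)C/C(C)=C/I
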